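## Retrosynthetic overview

1. Ring numbering used below: C1 ketone, C2 (N), C3, C4 carbinol, C5–C6 oxirane. The last bond made is the vinyl–dienyl bond of the triene, by Stille coupling of a C4-(E)-stannylvinyl epoxyquinol with the (2E,4E)-5-bromodienamide of the aminocyclopentenone.
2. The C4 carbinol comes from addition of (E)-Bu3SnCH=CHLi to the C4 ketone of a C1-ketal-protected epoxyquinone, anti to the oxirane; ketal hydrolysis then frees C1=O.
3. Key disconnection: the spiro-1,3-dioxane (C1 ketal) and the C5–C6 oxirane are both formed in one flask from a 3-acylamino-4-(hydroxyalkoxy)phenol, by dearomative spiroketalization followed by asymmetric epoxidation.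
4. That phenol comes from 4-fluoro-3-nitrophenol, (2R,4R)-pentane-2,4-diol (SNAr with retention) and the dienoic acid made by vinylogous HWE from cyclohexanecarbaldehyde.
5. Ring order: the cyclohexane, the six-membered carbocycle (as a benzene) and the cyclopentenone are bought; dioxane and oxirane are made together in step 6; the dioxane is removed in step 8.

Assumption: (2R,4R)-pentane-2,4-diol, (E)-1,2-bis(tributylstannyl)ethene, glutaconaldehyde potassium salt, 2-amino-3-hydroxycyclopent-2-en-1-one hydrochloride and N-benzylcinchonidinium chloride are bought as catalogue chemicals.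

## Route

Step 1
Reactants: 1 cyclohexanecarbaldehyde; 2 triethyl 4-phosphonocrotonate (ethyl (2E)-4-(diethoxyphosphoryl)but-2-enoate)
Product: 4 (2E,4E)-5-cyclohexylpenta-2,4-dienoic acid, via ethyl dienoate 3 (not isolated)
Conditions: LiOH·H2O, 4 Å MS, THF, reflux; then H2O–MeOH, 50 °C; 1 M HCl work-up
Reagents that add atoms: lithium hydroxide, [Li+].[OH-]
Why: Vinylogous Horner–Wadsworth–Emmons olefination (2E is carried in from 2, the new 4E alkene is the normal outcome for a stabilised phosphonate anion) followed in the same pot by saponification; no stereocentre is formed and the acid is purified by crystallisation.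

Step 2
Reactants: 5 4-fluoro-3-nitrophenol
Product: 6 4-(benzyloxy)-1-fluoro-2-nitrobenzene
Conditions: BnBr, K2CO3, DMF, rt
Reagents that add atoms: benzyl bromide, BrCc1ccccc1
Why: Williamson etherification; capping the phenol keeps the ring free of a phenoxide donor so the fluoride ortho to the nitro group stays SNAr-active, and the benzyl group later leaves in the same hydrogenation that reduces the nitro group.

Step 3
Reactants: 6 4-(benzyloxy)-1-fluoro-2-nitrobenzene; 7 (2R,4R)-pentane-2,4-diol
Product: 8 (2R,4R)-4-[4-(benzyloxy)-2-nitrophenoxy]pentan-2-ol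
Conditions: 7 (3 equiv), NaH (1.1 equiv), THF, 0 °C → rt
Reagents that add atoms: none
Why: SNAr of the diol mono-alkoxide on the ortho-fluoronitroarene; the new C–O bond is made at the aryl carbon, so both carbinol centres keep the (R) configuration (a Mitsunobu etherification would invert one of them and destroy the C2 symmetry needed in step 6).

Step 4
Reactants: 8 (2R,4R)-4-[4-(benzyloxy)-2-nitrophenoxy]pentan-2-ol
Product: 9 3-amino-4-{[(2R,4R)-4-hydroxypentan-2-yl]oxy}phenol
Conditions: H2 (1 atm), 10% Pd/C, EtOH, rt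
Reagents that add atoms: none
Why: Catalytic hydrogenation reduces the nitro group and removes the O-benzyl group by hydrogenolysis in one step, while the sec-alkyl aryl ether and both stereocentres are untouched; the air-sensitive aminophenol is used at once.

Step 5
Reactants: 4 (2E,4E)-5-cyclohexylpenta-2,4-dienoic acid; 9 3-amino-4-{[(2R,4R)-4-hydroxypentan-2-yl]oxy}phenol
Product: 11 (2E,4E)-5-cyclohexyl-N-(5-hydroxy-2-{[(2R,4R)-4-hydroxypentan-2-yl]oxy}phenyl)penta-2,4-dienamide, via acid chloride 10 (not isolated)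
Conditions: 4, (COCl)2, cat. DMF, CH2Cl2, 0 °C → rt, evaporate; then 9, NaHCO3, THF–H2O, 0 °C
Reagents that add atoms: none
Why: Schotten–Baumann N-acylation; under bicarbonate the aniline nitrogen is far more nucleophilic than the phenol or the secondary alcohol, so one equivalent of acid chloride gives the anilide only.

Step 6
Reactants: 11 (2E,4E)-5-cyclohexyl-N-(5-hydroxy-2-{[(2R,4R)-4-hydroxypentan-2-yl]oxy}phenyl)penta-2,4-dienamide
Product: 13 (2E,4E)-5-cyclohexyl-N-[(1'R,4R,6R,6'S)-4,6-dimethyl-5'-oxospiro[1,3-dioxane-2,2'-[7]oxabicyclo[4.1.0]hept[3]en]-3'-yl]penta-2,4-dienamide, via spiroketal dienone 12 (not isolated)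
Conditions: PhI(OAc)2 (1.05 equiv), CH2Cl2, 0 °C, 20 min; then, same flask, PhMe, N-benzylcinchonidinium chloride (10 mol %), t-BuOOH (70 % aq), 1 M NaOH, 0 °C → rt
Reagents that add atoms: tert-butyl hydroperoxide, CC(C)(C)OO
Why: Proposed new method: PhI(OAc)2 converts the phenol into an aryloxy-λ3-iodane that loses PhI as the tethered secondary OH attacks the alkoxy-bearing para carbon (dearomative spiroketalization, known for ω-hydroxyalkyl hydroquinone ethers; the C2-symmetric diol makes the spiro carbon non-stereogenic, so a single dienone forms), and because no alcohol solvent is needed the same flask is then made biphasic so that t-BuOO−, ion-paired with the cinchonidinium catalyst, adds to C6 of the only electrophilic enone (the C2=C3 enamide is a deactivated vinylogous imide) and closes the oxirane (Weitz–Scheffer epoxidation, Wynberg-type phase transfer); the closest known chemistry is the stepwise PhI(OAc)2/MeOH ketalization and cinchona phase-transfer epoxidation of 3-acylamino quinone monoketals, from which the facial sense is taken by analogy, and the (R,R)-dioxane turns any wrong-face epoxide into a diastereomer removed by chromatography, so C5/C6 are secured as (5S,6R) and both new rings are formed in this one operation.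

Step 7
Reactants: 13 the (1'R,6'S)-epoxy spiroketal from step 6; 14 (E)-1,2-bis(tributylstannyl)ethene
Product: 16 (2E,4E)-5-cyclohexyl-N-[(1'R,4R,5'S,6R,6'S)-5'-hydroxy-4,6-dimethyl-5'-[(E)-2-(tributylstannyl)ethenyl]spiro[1,3-dioxane-2,2'-[7]oxabicyclo[4.1.0]hept[3]en]-3'-yl]penta-2,4-dienamide, via stannylvinyllithium 15 (not isolated)
Conditions: 14 (3.3 equiv), n-BuLi (3.2 equiv), THF, −78 °C, 1 h; then 13, −78 → −40 °C; aq NH4Cl
Reagents that add atoms: none
Why: Tin–lithium exchange gives the (E)-vinyllithium with retention; its first equivalent removes the amide N–H (the amidate shields the dienamide from conjugate addition) and the next adds 1,2 to the C4 ketone from the face opposite the adjacent oxirane oxygen, which places the C4 hydroxyl syn to the epoxide (the C4 centre of the target; descriptor S here only because the stannylvinyl group outranks C3).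

Step 8
Reactants: 16 the stannylvinyl carbinol spiroketal from step 7
Product: 17 (2E,4E)-5-cyclohexyl-N-[(1R,5S,6S)-5-hydroxy-2-oxo-5-[(E)-2-(tributylstannyl)ethenyl]-7-oxabicyclo[4.1.0]hept-3-en-3-yl]penta-2,4-dienamide
Conditions: Montmorillonite K10, wet CH2Cl2, rt
Reagents that add atoms: water, O
Why: Mild heterogeneous acid-catalysed ketal hydrolysis; the trans-4,6-dimethyl-1,3-dioxane cannot adopt a strain-free chair (it behaves like an anti-1,3-diol acetonide) and so opens far more readily than an ordinary cyclic ketal, and no stereocentre is touched.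

Step 9
Reactants: 18 glutaconaldehyde potassium salt (potassium (1E,3E)-5-oxopenta-1,3-dien-1-olate)
Product: 19 (2E,4E)-5-bromopenta-2,4-dienal
Conditions: Ph3PBr2, CH2Cl2, 0 °C → rt
Reagents that add atoms: dibromotriphenylphosphorane, BrP(Br)(c1ccccc1)(c1ccccc1)c1ccccc1
Why: Deoxybromination of the vinylogous formate anion: O-phosphonium formation, then addition–elimination by bromide driven by Ph3P=O loss, giving the thermodynamically favoured E,E push–pull dienal.

Step 10
Reactants: 19 (2E,4E)-5-bromopenta-2,4-dienal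
Product: 20 (2E,4E)-5-bromopenta-2,4-dienoic acid
Conditions: NaClO2, NaH2PO4, 2-methylbut-2-ene, t-BuOH–H2O, rt
Reagents that add atoms: sodium chlorite, [Na+].[O-]Cl=O
Why: Pinnick (Lindgren–Kraus) oxidation converts the enal into the acid without touching the vinyl bromide or the alkene geometry, the hypochlorite by-product being trapped by the alkene scavenger.

Step 11
Reactants: 20 (2E,4E)-5-bromopenta-2,4-dienoic acid; 21 2-amino-3-hydroxycyclopent-2-en-1-one hydrochloride
Product: 23 (2E,4E)-5-bromo-N-(2-hydroxy-5-oxocyclopent-1-en-1-yl)penta-2,4-dienamide, via acid chloride 22 (not isolated)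
Conditions: 20, (COCl)2, cat. DMF, CH2Cl2, 0 °C → rt, evaporate; then 21, Et3N, CH2Cl2, 0 °C → rt
Reagents that add atoms: none
Why: Acylation of the liberated enaminone; any O-acylated enol ester rearranges by O→N acyl shift to the more stable vinylogous-acid amide, and no stereocentre is involved.

Step 12
Reactants: 17 the stannylvinyl epoxyquinol from step 8; 23 (2E,4E)-5-bromo-N-(2-hydroxy-5-oxocyclopent-1-en-1-yl)penta-2,4-dienamide
Product: 24 (2E,4E)-5-cyclohexyl-N-[(1R,5R,6S)-5-hydroxy-5-[(1E,3E,5E)-7-[(2-hydroxy-5-oxocyclopent-1-en-1-yl)amino]-7-oxohepta-1,3,5-trien-1-yl]-2-oxo-7-oxabicyclo[4.1.0]hept-3-en-3-yl]penta-2,4-dienamide (target, CNP0111189.1)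
Conditions: PdCl2(MeCN)2 (10 mol %), DMF, rt, dark
Reagents that add atoms: none
Why: Ligand-free Stille cross-coupling of a vinylstannane with a vinyl bromide proceeds with retention at both alkenes and tolerates the free tertiary alcohol, epoxy ketone, enol and amides, completing the (1E,3E,5E)-triene without touching the three ring stereocentres.

## Compound list

1 | cyclohexanecarbaldehyde | O=CC1CCCCC1 | starting material
2 | triethyl 4-phosphonocrotonate (ethyl (2E)-4-(diethoxyphosphoryl)but-2-enoate) | CCOC(=O)/C=C/CP(=O)(OCC)OCC | starting material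
3 | ethyl (2E,4E)-5-cyclohexylpenta-2,4-dienoate | CCOC(=O)/C=C/C=C/C1CCCCC1 | intermediate
4 | (2E,4E)-5-cyclohexylpenta-2,4-dienoic acid | OC(=O)/C=C/C=C/C1CCCCC1 | intermediate
5 | 4-fluoro-3-nitrophenol | Oc1ccc(F)c(c1)[N+](=O)[O-] | starting material
6 | 4-(benzyloxy)-1-fluoro-2-nitrobenzene | [O-][N+](=O)c1cc(OCc2ccccc2)ccc1F | intermediate
7 | (2R,4R)-pentane-2,4-diol | C[C@@H](O)C[C@@H](C)O | starting material
8 | (2R,4R)-4-[4-(benzyloxy)-2-nitrophenoxy]pentan-2-ol | C[C@@H](O)C[C@@H](C)Oc1ccc(OCc2ccccc2)cc1[N+](=O)[O-] | intermediate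
9 | 3-amino-4-{[(2R,4R)-4-hydroxypentan-2-yl]oxy}phenol | C[C@@H](O)C[C@@H](C)Oc1ccc(O)cc1N | intermediate
10 | (2E,4E)-5-cyclohexylpenta-2,4-dienoyl chloride | ClC(=O)/C=C/C=C/C1CCCCC1 | intermediate
11 | (2E,4E)-5-cyclohexyl-N-(5-hydroxy-2-{[(2R,4R)-4-hydroxypentan-2-yl]oxy}phenyl)penta-2,4-dienamide | O=C(/C=C/C=C/C1CCCCC1)Nc1cc(O)ccc1O[C@H](C)C[C@@H](C)O | intermediate
12 | (2E,4E)-5-cyclohexyl-N-[(2R,4R)-2,4-dimethyl-9-oxo-1,5-dioxaspiro[5.5]undeca-7,10-dien-7-yl]penta-2,4-dienamide (spiroketal dienone) | O=C(/C=C/C=C/C1CCCCC1)NC1=CC(=O)C=CC12O[C@H](C)C[C@@H](C)O2 | intermediate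
13 | (2E,4E)-5-cyclohexyl-N-[(1'R,4R,6R,6'S)-4,6-dimethyl-5'-oxospiro[1,3-dioxane-2,2'-[7]oxabicyclo[4.1.0]hept[3]en]-3'-yl]penta-2,4-dienamide (epoxy spiroketal) | O=C(/C=C/C=C/C1CCCCC1)NC1=CC(=O)[C@H]2O[C@H]2C13O[C@H](C)C[C@@H](C)O3 | intermediate
14 | (E)-1,2-bis(tributylstannyl)ethene | CCCC[Sn](CCCC)(CCCC)/C=C/[Sn](CCCC)(CCCC)CCCC | starting material
15 | [(E)-2-(tributylstannyl)ethenyl]lithium | [Li]/C=C/[Sn](CCCC)(CCCC)CCCC | intermediate
16 | (2E,4E)-5-cyclohexyl-N-[(1'R,4R,5'S,6R,6'S)-5'-hydroxy-4,6-dimethyl-5'-[(E)-2-(tributylstannyl)ethenyl]spiro[1,3-dioxane-2,2'-[7]oxabicyclo[4.1.0]hept[3]en]-3'-yl]penta-2,4-dienamide | O=C(/C=C/C=C/C1CCCCC1)NC1=C[C@](O)(/C=C/[Sn](CCCC)(CCCC)CCCC)[C@H]2O[C@H]2C13O[C@H](C)C[C@@H](C)O3 | intermediate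
17 | (2E,4E)-5-cyclohexyl-N-[(1R,5S,6S)-5-hydroxy-2-oxo-5-[(E)-2-(tributylstannyl)ethenyl]-7-oxabicyclo[4.1.0]hept-3-en-3-yl]penta-2,4-dienamide | O=C(/C=C/C=C/C1CCCCC1)NC1=C[C@](O)(/C=C/[Sn](CCCC)(CCCC)CCCC)[C@H]2O[C@H]2C1=O | intermediate
18 | glutaconaldehyde potassium salt (potassium (1E,3E)-5-oxopenta-1,3-dien-1-olate) | [K+].[O-]/C=C/C=C/C=O | starting material
19 | (2E,4E)-5-bromopenta-2,4-dienal | O=C/C=C/C=C/Br | intermediate
20 | (2E,4E)-5-bromopenta-2,4-dienoic acid | OC(=O)/C=C/C=C/Br | intermediate
21 | 2-amino-3-hydroxycyclopent-2-en-1-one hydrochloride | Cl.NC1=C(O)CCC1=O | starting material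
22 | (2E,4E)-5-bromopenta-2,4-dienoyl chloride | ClC(=O)/C=C/C=C/Br | intermediate
23 | (2E,4E)-5-bromo-N-(2-hydroxy-5-oxocyclopent-1-en-1-yl)penta-2,4-dienamide | O=C(/C=C/C=C/Br)NC1=C(O)CCC1=O | intermediate
24 | (2E,4E)-5-cyclohexyl-N-[(1R,5R,6S)-5-hydroxy-5-[(1E,3E,5E)-7-[(2-hydroxy-5-oxocyclopent-1-en-1-yl)amino]-7-oxohepta-1,3,5-trien-1-yl]-2-oxo-7-oxabicyclo[4.1.0]hept-3-en-3-yl]penta-2,4-dienamide | O=C(/C=C/C=C/C1CCCCC1)NC1=C[C@](O)(/C=C/C=C/C=C/C(=O)NC2=C(O)CCC2=O)[C@H]2O[C@H]2C1=O | target

## Step count and risks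

Total step count: 12.
Longest linear sequence: 8 steps (steps 2, 3, 4, 5, 6, 7, 8 and 12, from 5).

Three steps most likely to fail:

Step 6. The one-flask sequence may suffer from carried-over iodobenzene and acetate, and the phase-transfer catalyst may give poor facial control or low conversion on this dienamide spiroketal; the catalyst sense is taken by analogy and must be confirmed. The fallback replaces catalyst control by an auxiliary-based resolution in two separate steps. Setting out from 11, the oxidation is run alone (PhI(OAc)2, MeCN, 0 °C) and spiroketal dienone 12 is isolated. It is then epoxidised with no chiral reagent (30 % H2O2, K2CO3, THF–H2O, 0 °C), which gives 13 together with its oxirane-epimeric diastereomer, the (1'S,6'R)-epoxy spiroketal F1. Because the (R,R)-dioxane makes these two diastereomers and not enantiomers, they are separated by chromatography or crystallisation, and the route is rejoined at 13.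

Step 7. Tin–lithium exchange may be incomplete, or the basic vinyllithium may attack the dienamide or the oxirane of the N–H-bearing substrate. The fallback builds the stannylvinyl group from an alkyne instead of a stannylvinyl anion. Setting out from 13, ethynylmagnesium bromide (3 equiv, THF, −78 → 0 °C) adds to the C4 ketone anti to the oxirane to give the ethynyl carbinol F2. Palladium-catalysed syn-hydrostannylation (Bu3SnH, cat. PdCl2(PPh3)2, THF, 0 °C) then places tin at the unhindered terminal carbon with E geometry, and the route is rejoined at 16.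

Step 8. A cyclic ketal needs more acid than a dimethyl ketal, and the vinylstannane (protodestannylation) and the tertiary allylic alcohol may not survive it. The fallback changes the order so that the C–Sn bond is gone before any acid is used. Setting out from 16, the Stille coupling with 23 (PdCl2(MeCN)2, DMF, rt) is run first to give the ketal-protected target F3. The dioxane is then hydrolysed as the last operation (K10 clay in wet CH2Cl2, or 80 % aq AcOH, rt), and the route is rejoined at 24.

## Further compounds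

F1 | step 6 | (2E,4E)-5-cyclohexyl-N-[(1'S,4R,6R,6'R)-4,6-dimethyl-5'-oxospiro[1,3-dioxane-2,2'-[7]oxabicyclo[4.1.0]hept[3]en]-3'-yl]penta-2,4-dienamide | O=C(/C=C/C=C/C1CCCCC1)NC1=CC(=O)[C@@H]2O[C@@H]2C13O[C@H](C)C[C@@H](C)O3
F2 | step 7 | (2E,4E)-5-cyclohexyl-N-[(1'R,4R,5'S,6R,6'S)-5'-ethynyl-5'-hydroxy-4,6-dimethylspiro[1,3-dioxane-2,2'-[7]oxabicyclo[4.1.0]hept[3]en]-3'-yl]penta-2,4-dienamide | O=C(/C=C/C=C/C1CCCCC1)NC1=C[C@](O)(C#C)[C@H]2O[C@H]2C13O[C@H](C)C[C@@H](C)O3
F3 | step 8 | (2E,4E)-5-cyclohexyl-N-[(1'R,4R,5'R,6R,6'S)-5'-hydroxy-5'-[(1E,3E,5E)-7-[(2-hydroxy-5-oxocyclopent-1-en-1-yl)amino]-7-oxohepta-1,3,5-trien-1-yl]-4,6-dimethylspiro[1,3-dioxane-2,2'-[7]oxabicyclo[4.1.0]hept[3]en]-3'-yl]penta-2,4-dienamide | O=C(/C=C/C=C/C1CCCCC1)NC1=C[C@](O)(/C=C/C=C/C=C/C(=O)NC2=C(O)CCC2=O)[C@H]2O[C@H]2C13O[C@H](C)C[C@@H](C)O3
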